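**Retrosynthetic overview**

1. Target locants: ring A = C1(CMe2)–C2(HBr)–C3(HOH)–C4H2–C5(=CH2)–C6; ring B = C6–C7H2–C8(HBr)–C9(Cl)(CH3)–C10H2–C11H2. The strategy rests on ring B being the spiro carbon C6 plus the five-carbon chain C7–C11, whose bromomethine C8 and chloro-methyl carbon C9 are adjacent and trans. The chain is therefore made open with both halogens in place, and ring B is closed last at C6–C7.
2. Chain: syn-carbocupration of a pent-2-ynoate gives the (Z)-allylic alcohol, and catalytic enantioselective bromochlorination sets C8 and C9. The Z olefin is required: anti addition across it gives the trans ring halogens, whereas an E olefin would give the cis pair.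
3. Ring A is bought as dimedone. Its ethyl vinylogous ester is alkylated at the α′ carbon (the future C6) with the chain iodide (C11); the α′ enolate then displaces the C7 mesylate, closing ring B and setting C6. Ring order: A from dimedone, B in step 11.
4. Ring A finish: the C5 carbonyl becomes a (trimethylsilyl)methyl enone (1,2-addition with transposition), C2 is brominated through the α′ enolate, fluoride-triggered desilylation with α-protonation gives the 5-methylidene 3-ketone, and i-Bu2AlH gives the cis bromohydrin.

Key step: step 11

Remarks: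
- All spiro compounds carry the locants of the target given in line 1.
- In step 5 the ligand enantiomer is the one that delivers the (2R,3R) bromochloride; the sense of induction is to be confirmed on 8 before material is committed.
- The ring A bromine centre C2 is not expected to be controlled by ring B (see step 13); its epimers are separated.

**Route**

Step 1
Reactants: 1 but-3-yn-1-ol
Product: 2 tert-butyl(but-3-yn-1-yloxy)dimethylsilane
Conditions: TBSCl, imidazole, CH2Cl2, 0 °C to rt
Reagents that add atoms: tert-butyldimethylsilyl chloride, CC(C)(C)[Si](C)(C)Cl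
Why: Standard silylation of a primary alcohol; the silyl ether should survive the organolithium, cuprate, hydride and titanium steps and come off later with HF without harming a sulfonate.

Step 2
Reactants: 2 tert-butyl(but-3-yn-1-yloxy)dimethylsilane
Product: 4 methyl 5-[(tert-butyldimethylsilyl)oxy]pent-2-ynoate, via lithium acetylide 3 (not isolated)
Conditions: n-BuLi, THF, −78 °C; then ClCO2Me, −78 to 0 °C
Reagents that add atoms: methyl chloroformate, COC(=O)Cl
Why: C-acylation of a lithium acetylide with a chloroformate, a routine way to a 2-ynoate.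

Step 3
Reactants: 4 methyl 5-[(tert-butyldimethylsilyl)oxy]pent-2-ynoate
Product: 6 methyl (Z)-5-[(tert-butyldimethylsilyl)oxy]-3-methylpent-2-enoate, via alkenylcuprate 5 (not isolated)
Conditions: Me2CuLi (from CuI and MeLi), THF, −78 °C; then MeOH, −78 °C
Reagents that add atoms: lithium dimethylcuprate, [Li+].C[Cu-]C
Why: syn-Carbocupration of a 2-ynoate puts methyl and copper on the same side, and protonation with retention at −78 °C (before the alkenylcuprate can isomerise) leaves the silyloxyethyl chain cis to the ester, i.e. the Z olefin.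

Step 4
Reactants: 6 methyl (Z)-5-[(tert-butyldimethylsilyl)oxy]-3-methylpent-2-enoate
Product: 7 (Z)-5-[(tert-butyldimethylsilyl)oxy]-3-methylpent-2-en-1-ol
Conditions: i-Bu2AlH, CH2Cl2, −78 °C; aq. potassium sodium tartrate work-up
Reagents that add atoms: none
Why: 1,2-Reduction of an enoate to the allylic alcohol with retention of olefin geometry.

Step 5
Reactants: 7 (Z)-5-[(tert-butyldimethylsilyl)oxy]-3-methylpent-2-en-1-ol
Product: 8 (2R,3R)-2-bromo-5-[(tert-butyldimethylsilyl)oxy]-3-chloro-3-methylpentan-1-ol
Conditions: NBS, ClTi(OiPr)3, chiral tridentate salicylaldimine amino-alcohol (Schiff-base) ligand (20 mol%), hexanes, −20 °C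
Reagents that add atoms: N-bromosuccinimide, O=C1CCC(=O)N1Br; chlorotitanium triisopropoxide, CC(C)O[Ti](Cl)(OC(C)C)OC(C)C
Why: Catalytic enantioselective bromochlorination of an allylic alcohol: the titanium-bound alkoxide and chiral ligand select the olefin face for bromonium formation, and chloride opens it anti at the tertiary carbon, so the Z olefin gives the (2R,3R) pair with Br on C2 and Cl on C3 (the future trans C8/C9 of ring B).

Step 6
Reactants: 8 (2R,3R)-2-bromo-5-[(tert-butyldimethylsilyl)oxy]-3-chloro-3-methylpentan-1-ol
Product: 9 (2R,3R)-2-bromo-5-[(tert-butyldimethylsilyl)oxy]-3-chloro-3-methylpentyl methanesulfonate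
Conditions: MsCl, Et3N, CH2Cl2, −20 °C
Reagents that add atoms: methanesulfonyl chloride, CS(=O)(=O)Cl
Why: Sulfonylation of the primary alcohol; it masks the bromohydrin oxygen (whose alkoxide would close to an epoxide under any later base) and installs the leaving group of the key step.

Step 7
Reactants: 9 (2R,3R)-2-bromo-5-[(tert-butyldimethylsilyl)oxy]-3-chloro-3-methylpentyl methanesulfonate
Product: 10 (2R,3R)-2-bromo-3-chloro-5-hydroxy-3-methylpentyl methanesulfonate
Conditions: HF·pyridine, THF, 0 °C; used at once
Reagents that add atoms: none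
Why: Non-basic fluoride desilylation leaves the sulfonate and both carbon–halogen bonds alone; immediate use avoids slow ring closure of the free alcohol onto the mesylate.

Step 8
Reactants: 10 (2R,3R)-2-bromo-3-chloro-5-hydroxy-3-methylpentyl methanesulfonate
Product: 11 (2R,3R)-2-bromo-3-chloro-5-iodo-3-methylpentyl methanesulfonate
Conditions: I2, PPh3, imidazole, CH2Cl2, 0 °C
Reagents that add atoms: iodine, II
Why: Appel-type iodination of the unhindered primary alcohol; the β-branched mesylate next to the bromomethine is far less open to iodide at 0 °C.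

Step 9
Reactants: 12 dimedone
Product: 13 3-ethoxy-5,5-dimethylcyclohex-2-en-1-one
Conditions: EtOH, TsOH (cat.), toluene, reflux, Dean–Stark
Reagents that add atoms: ethanol, CCO
Why: Acid-catalysed enol etherification of the symmetrical 1,3-dione gives a single vinylogous ester.

Step 10
Reactants: 13 3-ethoxy-5,5-dimethylcyclohex-2-en-1-one; 11 (2R,3R)-2-bromo-3-chloro-5-iodo-3-methylpentyl methanesulfonate
Product: 15 (2R,3R)-2-bromo-3-chloro-5-(4-ethoxy-6,6-dimethyl-2-oxocyclohex-3-en-1-yl)-3-methylpentyl methanesulfonate (both epimers at the ring carbon), via lithium enolate 14 (not isolated)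
Conditions: LiN(i-Pr)2, THF, −78 °C; then 11, DMPU, −78 to −30 °C
Reagents that add atoms: none
Why: Stork–Danheiser kinetic α′-alkylation of a 3-alkoxyenone; the unbranched primary iodide should react much faster than the β-branched β-bromo mesylate, and the new ring stereocentre is left unassigned because it is deprotonated in the next step.

Step 11
Reactants: 15 (2R,3R)-2-bromo-3-chloro-5-(4-ethoxy-6,6-dimethyl-2-oxocyclohex-3-en-1-yl)-3-methylpentyl methanesulfonate
Product: 17 (6S,8R,9R)-8-bromo-9-chloro-3-ethoxy-1,1,9-trimethylspiro[5.5]undec-3-en-5-one, via potassium enolate 16 (not isolated)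
Conditions: KN(SiMe3)2 (1.05 equiv), THF (0.02 M), −78 to 0 °C
Reagents that add atoms: none
Why: KN(SiMe3)2 removes the hydrogen on the future C6 (α′ to the vinylogous-ester carbonyl), and the fully substituted enolate carbon of 16 displaces the primary C7 mesylate by intramolecular SN2; the closest known reaction type is the second stage of a Stork–Danheiser α′,α′-dialkylation, i.e. spiroannulation of 3-alkoxycyclohexenone α′ enolates by intramolecular alkylation. Ring B closes in a 6-exo-tet mode with the enolate double bond exocyclic to the forming ring, a geometry that favours C-alkylation, whereas O-alkylation would need an eight-membered ring. The new stereocentre C6 is set by C8 and C9 through a chair-like transition state in which Br (C8), Cl (C9) and the bulky CMe2 arm (C1) are all equatorial on the forming ring while the C9 methyl and the planar enolate carbon C5 are axial; the competing chairs carry an axial bromine next to the axial ring A arm or put the CMe2 group axial over ring B. The step needs the primary sulfonate to react in preference to the secondary bromide and the tertiary chloride, which the substrate secures because attack at C8 would be a 5-exo displacement at a carbon flanked by the fully substituted C9 and attack at C9 would give a four-membered ring. It also needs α′ and not γ (C2) enolisation to be productive, and the γ dienolate can only reach C7 through an eight-membered ring and can return by proton transfer, so only the C6 enolate leads on. One equivalent of base and low temperature are chosen so that E2 loss of the mesylate through the acidified bromomethine hydrogen does not take over.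

Step 12
Reactants: 17 (6S,8R,9R)-8-bromo-9-chloro-3-ethoxy-1,1,9-trimethylspiro[5.5]undec-3-en-5-one
Product: 19 (6S,8R,9R)-8-bromo-9-chloro-1,1,9-trimethyl-5-[(trimethylsilyl)methyl]spiro[5.5]undec-4-en-3-one, via tertiary alcohol 18 (not isolated)
Conditions: Me3SiCH2Li, CeCl3, THF, −78 °C; then 1 M HCl, THF, 0 °C, short contact
Reagents that add atoms: (trimethylsilyl)methyllithium, [Li]C[Si](C)(C)C; water, O
Why: Stork–Danheiser sequence: the weakly basic organocerium reagent adds 1,2 to the hindered vinylogous-ester carbonyl, and brief dilute acid removes water and ethanol with carbonyl transposition to the 3-(silylmethyl)enone while the allylic C–Si bond is kept; no stereocentre remains at C5.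

Step 13
Reactants: 19 (6S,8R,9R)-8-bromo-9-chloro-1,1,9-trimethyl-5-[(trimethylsilyl)methyl]spiro[5.5]undec-4-en-3-one
Product: 21 (2R,6R,8R,9R)-2,8-dibromo-9-chloro-1,1,9-trimethyl-5-[(trimethylsilyl)methyl]spiro[5.5]undec-4-en-3-one, via lithium enolate 20 (not isolated)
Conditions: LiN(i-Pr)2, THF, −78 °C; then NBS, THF, −78 °C; HPLC separation of the C2 epimers
Reagents that add atoms: N-bromosuccinimide, O=C1CCC(=O)N1Br
Why: Kinetic α′-deprotonation of a 3-substituted cyclohex-2-enone at C2 (isophorone-type regiochemistry) and bromination of the cross-conjugated enolate; ring B lies almost mirror-symmetrically above and below the enolate plane (the two faces differ only by the remote equatorial C8 bromine), so no useful facial bias is expected at the new C2 centre, and the (2R) epimer is therefore taken by chromatography while the (2S) epimer is returned by deprotonation and reprotonation at C2.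

Step 14
Reactants: 21 (2R,6R,8R,9R)-2,8-dibromo-9-chloro-1,1,9-trimethyl-5-[(trimethylsilyl)methyl]spiro[5.5]undec-4-en-3-one
Product: 23 (2R,6R,8R,9R)-2,8-dibromo-9-chloro-1,1,9-trimethyl-5-methylidenespiro[5.5]undecan-3-one, via ammonium dienolate 22 (not isolated)
Conditions: Bu4NF, AcOH, THF, −78 to −20 °C
Reagents that add atoms: none
Why: Fluoride attacks silicon of the γ-silyl enone (a vinylogous α-silyl ketone) and releases the extended dienolate 22 at one defined site, and the acetic acid present protonates it kinetically at the α-carbon C4 (the classical deconjugation of dienolates), leaving the double bond exocyclic at C5; the buffer should keep C2 from enolising.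

Step 15
Reactants: 23 (2R,6R,8R,9R)-2,8-dibromo-9-chloro-1,1,9-trimethyl-5-methylidenespiro[5.5]undecan-3-one
Product: 24 (2R,3S,6R,8R,9R)-2,8-dibromo-9-chloro-1,1,9-trimethyl-5-methylidenespiro[5.5]undecan-3-ol
Conditions: i-Bu2AlH, CH2Cl2, −78 °C
Reagents that add atoms: none
Why: Substrate-controlled reduction of an α-bromo ketone in the chair with Br equatorial: the axial methyl on C1 blocks axial approach, so hydride enters equatorially and the new C3 hydroxyl is axial and cis to the bromine (3S); the alkyl halides and the 1,1-disubstituted olefin are inert at −78 °C.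

**Compound list**

1 | but-3-yn-1-ol | C#CCCO | starting material
2 | tert-butyl(but-3-yn-1-yloxy)dimethylsilane | C#CCCO[Si](C)(C)C(C)(C)C | intermediate
3 | lithium acetylide of 2 (not isolated) | [Li]C#CCCO[Si](C)(C)C(C)(C)C | intermediate
4 | methyl 5-[(tert-butyldimethylsilyl)oxy]pent-2-ynoate | COC(=O)C#CCCO[Si](C)(C)C(C)(C)C | intermediate
5 | lithium alkenyl(methyl)cuprate from syn-addition to 4, Cu cis to the new methyl (not isolated) | [Li+].COC(=O)/C([Cu-]C)=C(/C)CCO[Si](C)(C)C(C)(C)C | intermediate
6 | methyl (Z)-5-[(tert-butyldimethylsilyl)oxy]-3-methylpent-2-enoate | COC(=O)/C=C(\CCO[Si](C)(C)C(C)(C)C)C | intermediate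
7 | (Z)-5-[(tert-butyldimethylsilyl)oxy]-3-methylpent-2-en-1-ol | OC/C=C(\CCO[Si](C)(C)C(C)(C)C)C | intermediate
8 | (2R,3R)-2-bromo-5-[(tert-butyldimethylsilyl)oxy]-3-chloro-3-methylpentan-1-ol | CC(C)(C)[Si](C)(C)OCC[C@@](C)(Cl)[C@H](Br)CO | intermediate
9 | (2R,3R)-2-bromo-5-[(tert-butyldimethylsilyl)oxy]-3-chloro-3-methylpentyl methanesulfonate | CC(C)(C)[Si](C)(C)OCC[C@@](C)(Cl)[C@H](Br)COS(C)(=O)=O | intermediate
10 | (2R,3R)-2-bromo-3-chloro-5-hydroxy-3-methylpentyl methanesulfonate | OCC[C@@](C)(Cl)[C@H](Br)COS(C)(=O)=O | intermediate
11 | (2R,3R)-2-bromo-3-chloro-5-iodo-3-methylpentyl methanesulfonate | ICC[C@@](C)(Cl)[C@H](Br)COS(C)(=O)=O | intermediate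
12 | dimedone (5,5-dimethylcyclohexane-1,3-dione) | CC1(C)CC(=O)CC(=O)C1 | starting material
13 | 3-ethoxy-5,5-dimethylcyclohex-2-en-1-one | CCOC1=CC(=O)CC(C)(C)C1 | intermediate
14 | lithium α′ enolate of 13 (not isolated) | CCOC1=CC(O[Li])=CC(C)(C)C1 | intermediate
15 | (2R,3R)-2-bromo-3-chloro-5-(4-ethoxy-6,6-dimethyl-2-oxocyclohex-3-en-1-yl)-3-methylpentyl methanesulfonate, ring carbon unassigned | CCOC1=CC(=O)C(CC[C@@](C)(Cl)[C@H](Br)COS(C)(=O)=O)C(C)(C)C1 | intermediate
16 | potassium α′ enolate of 15 (not isolated) | CCOC1=CC(O[K])=C(CC[C@@](C)(Cl)[C@H](Br)COS(C)(=O)=O)C(C)(C)C1 | intermediate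
17 | (6S,8R,9R)-8-bromo-9-chloro-3-ethoxy-1,1,9-trimethylspiro[5.5]undec-3-en-5-one | O=C1C=C(OCC)CC(C)(C)[C@@]12CC[C@@](C)(Cl)[C@H](Br)C2 | intermediate
18 | (6S,8R,9R)-8-bromo-9-chloro-3-ethoxy-1,1,9-trimethyl-5-[(trimethylsilyl)methyl]spiro[5.5]undec-3-en-5-ol, C5 unassigned (not isolated) | C[Si](C)(C)CC1(O)C=C(OCC)CC(C)(C)[C@@]12CC[C@@](C)(Cl)[C@H](Br)C2 | intermediate
19 | (6S,8R,9R)-8-bromo-9-chloro-1,1,9-trimethyl-5-[(trimethylsilyl)methyl]spiro[5.5]undec-4-en-3-one | C[Si](C)(C)CC1=CC(=O)CC(C)(C)[C@@]12CC[C@@](C)(Cl)[C@H](Br)C2 | intermediate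
20 | lithium C2 (α′) enolate of 19 (not isolated) | C[Si](C)(C)CC1=CC(O[Li])=CC(C)(C)[C@@]12CC[C@@](C)(Cl)[C@H](Br)C2 | intermediate
21 | (2R,6R,8R,9R)-2,8-dibromo-9-chloro-1,1,9-trimethyl-5-[(trimethylsilyl)methyl]spiro[5.5]undec-4-en-3-one | C[Si](C)(C)CC1=CC(=O)[C@H](Br)C(C)(C)[C@@]12CC[C@@](C)(Cl)[C@H](Br)C2 | intermediate
22 | tetrabutylammonium 3-oxido-3,5(exocyclic)-dienolate from desilylation of 21 (not isolated) | CCCC[N+](CCCC)(CCCC)CCCC.C=C1C=C([O-])[C@H](Br)C(C)(C)[C@@]12CC[C@@](C)(Cl)[C@H](Br)C2 | intermediate
23 | (2R,6R,8R,9R)-2,8-dibromo-9-chloro-1,1,9-trimethyl-5-methylidenespiro[5.5]undecan-3-one | C=C1CC(=O)[C@H](Br)C(C)(C)[C@@]12CC[C@@](C)(Cl)[C@H](Br)C2 | intermediate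
24 | (2R,3S,6R,8R,9R)-2,8-dibromo-9-chloro-1,1,9-trimethyl-5-methylidenespiro[5.5]undecan-3-ol | C=C1C[C@H](O)[C@H](Br)C(C)(C)[C@@]12CC[C@@](C)(Cl)[C@H](Br)C2 | target

**Step count**

Total: 15 steps. Longest linear sequence: 14 steps (steps 1–8 and 10–15, from but-3-yn-1-ol); step 9 is the one-step side branch from dimedone.

**Steps most likely to fail**

Step 11 (key step). The amide base may remove the C2 hydrogens or trigger E2 loss of methanesulfonate through the bromomethine hydrogen instead of forming the hindered C6 enolate. The displacement at a β-branched carbon by an enolate carbon next to CMe2 may also be too slow to compete. Fallback: setting out from 15, soft enolisation (Me3SiOSO2CF3, Et3N, CH2Cl2, 0 °C) should give the C6 trimethylsilyl dienol ether F1. An anhydrous fluoride source (Bu4N+ Ph3SiF2−, THF, 0 °C to rt) then frees the enolate with no amide base present, and the same 6-exo-tet closure (fluoride-promoted alkylation of an enol silane) brings the material back to the route at 17.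

Step 13. The bromination has no facial discrimination at C2, and the two C2 epimers, which differ only in how ring A sits relative to the remote ring B centres, may not separate. Fallback: setting out from 19, step 13 is run without separation, so 21 is carried together with its (2S) epimer F2 through the conditions of step 14. This gives 23 together with the (2S) ketone F3. The mixture is then reduced under catalyst control, using the enantiomer of 1-methyl-3,3-diphenyl-tetrahydropyrrolo[1,2-c][1,3,2]oxazaborole that is matched to 23 (20 mol%, catecholborane, toluene, −78 °C). Ketone 23 is reduced on the face it prefers anyway and gives 24. For F3 the catalyst and substrate preferences oppose each other, so it should react much more slowly and be removed as unchanged ketone. The fallback rejoins the route at 24.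

Step 14. The dienolate may be protonated at the exocyclic carbon (giving the conjugated 5-methyl enone), may lose bromide in a Favorskii-type process, or fluoride may enolise C2. Fallback: setting out from 21, the ketone is reduced first (i-Bu2AlH, CH2Cl2, −78 °C; same equatorial hydride delivery as in step 15) to the allylic alcohol F4, which still carries the allylsilane. Protodesilylation with allylic shift (CF3CO2H, CH2Cl2, −20 °C) then puts the proton on C4 and the double bond into the exocyclic position, rejoining the route at 24.

Further compounds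
F1 | step 11 | (2R,3R)-2-bromo-3-chloro-5-[4-ethoxy-6,6-dimethyl-2-(trimethylsilyloxy)cyclohexa-1,3-dien-1-yl]-3-methylpentyl methanesulfonate | CCOC1=CC(O[Si](C)(C)C)=C(CC[C@@](C)(Cl)[C@H](Br)COS(C)(=O)=O)C(C)(C)C1
F2 | step 13 | (2S,6R,8R,9R)-2,8-dibromo-9-chloro-1,1,9-trimethyl-5-[(trimethylsilyl)methyl]spiro[5.5]undec-4-en-3-one | C[Si](C)(C)CC1=CC(=O)[C@@H](Br)C(C)(C)[C@@]12CC[C@@](C)(Cl)[C@H](Br)C2
F3 | step 13 | (2S,6R,8R,9R)-2,8-dibromo-9-chloro-1,1,9-trimethyl-5-methylidenespiro[5.5]undecan-3-one | C=C1CC(=O)[C@@H](Br)C(C)(C)[C@@]12CC[C@@](C)(Cl)[C@H](Br)C2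
F4 | step 14 | (2R,3S,6R,8R,9R)-2,8-dibromo-9-chloro-1,1,9-trimethyl-5-[(trimethylsilyl)methyl]spiro[5.5]undec-4-en-3-ol | C[Si](C)(C)CC1=C[C@H](O)[C@H](Br)C(C)(C)[C@@]12CC[C@@](C)(Cl)[C@H](Br)C2
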